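Assumption: (−)-catechin, the (2S,3R) enantiomer, is taken as a purchasable compound; all phenols travel as benzyl ethers and the arene positions that must stay silent as bromides, removed together in the last step.

Atom labels. Lower unit: flavan numbering (O1, C2, C3, C4, C4a, C5–C8, C8a), with ring A (benzo ring), ring B (catechol) and ring C (pyran). Upper unit: dihydrobenzofuran O1′, C2′, C3′, C3a′, C4′–C7′, C7a′, with ring D (benzo ring) and ring E (dihydrofuran); the methine is C-α and its catechol is ring F.

## The problem

- The target joins two C6–C3–C6 units by a single C–C bond from the doubly benzylic methine C-α to C6 of ring A of a (2S,3S)-flavan-3-ol, the 2,3-cis series enantiomeric to natural epicatechin.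
- C-α (R) carries ring F, ring A and C2′ (S) of a 4,6-dihydroxy-2,3-dihydrobenzofuran. The two centres are contiguous but not in a common ring, and C-α cannot be corrected once made, so it has to be controlled from C2′ at the moment the C-α–C6 bond forms.
- Ring A has two nucleophilic carbons, C6 and C8; C8 is the more accessible, yet the link is at C6.
- All four arenes are polyphenols. The C-α–C6 bond can be cleaved by strong acid (retro-Friedel–Crafts), and C2 can epimerise in base through a quinone methide once the ring B phenols are free. The last step must therefore be neutral.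
- The enabling feature: the chain O1′–C2′(–C3′H2–ring D)–C-α(ring F) is what a 2,3-trans-flavan-3-ol becomes when its pyran oxygen O1 moves from C2 to C3. C-α is a former flavan C2, C2′ a former C3, and ring E is a contracted ring C.
- The target is therefore a hetero-dimer of two flavan-3-ols of the same 2S series that differ only at C3. One bought compound can supply both halves.

## Retrosynthesis

**10 ⇒ 9.** Eight O–benzyl bonds and three C–Br bonds are cut. Benzyl and bromine are chosen because one hydrogenolysis removes both, and because the bromines also steer the key step. The forward reaction must spare the cyclic benzylic ether C2–O1 and the C-α–C6 bond, which mild hydrogenolysis over Pd(OH)2/C does in this compound class.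

**9 ⇒ 7 + 5 (through cation 8).** Two bonds are cut together: C-α–C6 and O1′–C2′, with O1 returned to C-α to restore a pyran.
- Cutting only C-α–C6 would leave a dihydrobenzofuranyl carbinol that needs its own asymmetric synthesis.
- Cutting C-α–C6 while keeping the C3 oxygen leads to an aryl C–O exchange on ring D.
- The double cut instead gives two monomeric flavan-3-ol derivatives: mesylate 7 (2S,3R, trans) and bromide 5 (2S,3S, cis).
- Asked of the forward reaction: ionisation of 7 with 1,2-shift of O1 (inversion at C3, giving C2′ S); capture of cation 8 by C6 of 5 on the face flanked by O1′ (giving C-α R); no reaction at the electrophile's own ring.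

**7 ⇒ 6 ⇒ 2 and 5 ⇒ 4 ⇒ 3 ⇒ 2.**
- 7 is the mesylate of 6, which is 2 with both free ring positions brominated.
- 5 is the 8-bromide of 4, the C3 epimer of 2, reached by oxidation to ketone 3 and reduction from the face opposite the C2 aryl group.
- C2 (S) of 2 is thus the one stereocentre that persists into both 5 and 7.

**2 ⇒ 1.** The four phenolic O–benzyl bonds are cut; 1 is (−)-catechin.

## Roads not taken

**Alternative 1:** the most obvious cut, C-α–C6 alone.
- Forward key step: Lewis-acid Friedel–Crafts reaction of the preformed carbinol A1 with 5.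
- A1 would come from an (E)-1,3-diarylpropene by asymmetric epoxidation and 5-exo opening by the ring D phenoxide.
- The cation and its facial problem are the same as in the chosen plan. But A1 costs about six steps of its own, including epoxidation of an acid-sensitive electron-rich styrene, and its unbrominated ring D competes with 5 as nucleophile.
- The chosen plan draws the same cation from the common intermediate 2 in two steps and forms ring E in the same operation.

**Alternative 2:** cut C-α–C6 and keep the C3 oxygen as the furan oxygen.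
- Forward key step: acid-mediated arylative opening of ring C of the (2R,3S) dibromide A2 by 5, with inversion at C2, to the open-chain phenol A3.
- The stereochemical course is attractive. But ring D must then exchange its phenolic oxygen for the alcohol oxygen: triflation and a C–O coupling on zerovalent palladium in the presence of three aryl bromides.
- It also needs (+)-catechin as a second chiral starting material and two more steps.
- The chosen plan moves the oxygen along the chain rather than exchanging it on the ring.

**Alternative 3:** cut ring C of the lower unit and build it last.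
- C-α is para to O1 and flanked by O5 and O7, so the phenol A4 has two equivalent ortho positions and the C6/C8 question disappears by symmetry.
- Forward key step: cinnamylation of A4, asymmetric dihydroxylation, cyclisation and C3 inversion.
- This puts at least six linear steps after the fragment union, on the most valuable intermediate.
- The arene needed to make A4 reacts with benzylic cations ortho rather than para to its free oxygen, so the regiochemical problem is only moved.
- One bromine at C8 of 5 solves it in a single step.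

Key step: step 7

## Route

Step 1
Reactants: 1 (−)-catechin
Product: 2 (2S,3R)-5,7-bis(benzyloxy)-2-[3,4-bis(benzyloxy)phenyl]chroman-3-ol
Conditions: BnBr (4.5 equiv), K2CO3, DMF, 0 °C to rt
Reagents that add atoms: benzyl bromide, BrCc1ccccc1
Why: Williamson etherification; the four phenols are deprotonated by carbonate and the secondary alcohol is not, and the low temperature limits C-benzylation of ring A.

Step 2
Reactants: 2 (2S,3R)-5,7-bis(benzyloxy)-2-[3,4-bis(benzyloxy)phenyl]chroman-3-ol
Product: 3 (2S)-5,7-bis(benzyloxy)-2-[3,4-bis(benzyloxy)phenyl]chroman-3-one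
Conditions: Dess–Martin periodinane, water-saturated CH2Cl2, rt
Reagents that add atoms: none
Why: Dess–Martin oxidation of the secondary alcohol under neutral conditions, which should not enolise the ketone toward C2, now the only stereocentre.

Step 3
Reactants: 3 (2S)-5,7-bis(benzyloxy)-2-[3,4-bis(benzyloxy)phenyl]chroman-3-one
Product: 4 (2S,3S)-5,7-bis(benzyloxy)-2-[3,4-bis(benzyloxy)phenyl]chroman-3-ol
Conditions: LiBH(sec-Bu)3, THF, −78 °C; then H2O
Reagents that add atoms: none
Why: substrate-controlled reduction by a bulky hydride, which attacks C3 from the face opposite the C2 aryl group and so should give the 2,3-cis alcohol (C3 S); the low temperature avoids enolisation.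

Step 4
Reactants: 4 (2S,3S)-5,7-bis(benzyloxy)-2-[3,4-bis(benzyloxy)phenyl]chroman-3-ol
Product: 5 (2S,3S)-5,7-bis(benzyloxy)-2-[3,4-bis(benzyloxy)phenyl]-8-bromochroman-3-ol
Conditions: NBS (1.05 equiv), CH2Cl2, −78 °C to rt
Reagents that add atoms: N-bromosuccinimide, O=C1CCC(=O)N1Br
Why: electrophilic aromatic bromination; C8 is the more accessible of the two free positions of ring A (C6 lies between two benzyloxy groups), so one equivalent should block C8 and leave C6 as the only nucleophilic site.

Step 5
Reactants: 2 (2S,3R)-5,7-bis(benzyloxy)-2-[3,4-bis(benzyloxy)phenyl]chroman-3-ol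
Product: 6 (2S,3R)-5,7-bis(benzyloxy)-2-[3,4-bis(benzyloxy)phenyl]-6,8-dibromochroman-3-ol
Conditions: NBS (2.2 equiv), CH2Cl2, 0 °C to rt
Reagents that add atoms: N-bromosuccinimide, O=C1CCC(=O)N1Br
Why: twofold electrophilic bromination; both free positions of the phloroglucinol-type ring A are far more nucleophilic than ring B, so ring A should be fully substituted before ring B reacts.

Step 6
Reactants: 6 (2S,3R)-5,7-bis(benzyloxy)-2-[3,4-bis(benzyloxy)phenyl]-6,8-dibromochroman-3-ol
Product: 7 (2S,3R)-5,7-bis(benzyloxy)-2-[3,4-bis(benzyloxy)phenyl]-6,8-dibromochroman-3-yl methanesulfonate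
Conditions: (MeSO2)2O, Et3N, DMAP (cat.), CH2Cl2, −20 to 0 °C
Reagents that add atoms: methanesulfonic anhydride, CS(=O)(=O)OS(C)(=O)=O
Why: O-sulfonylation with retention at C3; the anhydride keeps chloride out of the flask, and the two bromines lower the donor strength of O1 so that the mesylate should survive isolation.

Step 7
Reactants: 7 (2S,3R)-5,7-bis(benzyloxy)-2-[3,4-bis(benzyloxy)phenyl]-6,8-dibromochroman-3-yl methanesulfonate; 5 (2S,3S)-5,7-bis(benzyloxy)-2-[3,4-bis(benzyloxy)phenyl]-8-bromochroman-3-ol
Product: 9 (2S,3S)-5,7-bis(benzyloxy)-2-[3,4-bis(benzyloxy)phenyl]-6-{(R)-[3,4-bis(benzyloxy)phenyl][(2S)-4,6-bis(benzyloxy)-5,7-dibromo-2,3-dihydro-1-benzofuran-2-yl]methyl}-8-bromochroman-3-ol, via ring-contracted benzylic cation 8 (not isolated)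
Conditions: 5 (2.0 equiv), 2,6-di-tert-butyl-4-methylpyridine (1.5 equiv), (CF3)2CHOH–CH2Cl2 4:1, 45 °C
Reagents that add atoms: none
Why: Proposed new method: in hexafluoroisopropanol the equatorial mesylate of the 2,3-trans half-chair should ionise with help from O1, which lies antiperiplanar to the C3–O bond and attacks C3 from the rear (3-exo-tet) while the O1–C2 bond breaks toward the 4-benzyloxybenzylic carbon, so that ring C contracts to ring E and cation 8 results; the closest known reactions are the anchimerically assisted ring contraction of 2,3-trans-flavan-3-yl and tetrahydropyran-3-yl sulfonates with capture by oxygen or halide nucleophiles and the Friedel–Crafts coupling of flavanyl benzylic cations at C6 of 8-bromoflavans, and only the capture of the ring-contracted cation by an arene is new. C2′ is set by that rear-side attack, a stereospecific inversion of C3 (R in 7, S at C2′ in 9). Cation 8 is stabilised by ring F and is captured only slowly by the hindered C6 of 5, while return of mesylate and capture by solvent are reversible, so C-α should be set on the relaxed cation under control of C2′. Allylic 1,3-strain holds H2′ in the plane of the cation beside ring F; the two faces are then flanked by O1′ and by C3′H2, and the arene should enter past the oxygen, anti to the C2′–C3′ bond, which is the R configuration. The C6 link is secured by the bromine at C8 of 5, which leaves C6 as the only free position of ring A. The bromines at C6 and C8 of 7 keep its own ring from acting as the nucleophile, and the diequatorial trans geometry, with no C–H or C–aryl bond antiperiplanar to the mesylate, secures oxygen shift over hydride or aryl shift.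

Step 8
Reactants: 9 (2S,3S)-5,7-bis(benzyloxy)-2-[3,4-bis(benzyloxy)phenyl]-6-{(R)-[3,4-bis(benzyloxy)phenyl][(2S)-4,6-bis(benzyloxy)-5,7-dibromo-2,3-dihydro-1-benzofuran-2-yl]methyl}-8-bromochroman-3-ol
Product: 10 (2S,3S)-2-(3,4-dihydroxyphenyl)-6-{(R)-(3,4-dihydroxyphenyl)[(2S)-4,6-dihydroxy-2,3-dihydro-1-benzofuran-2-yl]methyl}chromane-3,5,7-triol (CNP0161875.1)
Conditions: H2 (1 atm), Pd(OH)2/C, NaOAc, THF–MeOH–H2O, rt
Reagents that add atoms: none
Why: hydrogenolysis of eight benzyl ethers and hydrodebromination of three aryl bromides on heterogeneous palladium; acetate takes up HBr so that the acid-labile C-α–C6 bond is not exposed, and no stereocentre carries a hydrogenolysable acyclic benzylic C–O bond.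

## Compound list

1 | (−)-catechin, (2S,3R)-2-(3,4-dihydroxyphenyl)chromane-3,5,7-triol | Oc1cc2c(c(O)c1)C[C@@H](O)[C@H](c1ccc(O)c(O)c1)O2 | starting material
2 | (2S,3R)-5,7-bis(benzyloxy)-2-[3,4-bis(benzyloxy)phenyl]chroman-3-ol | c1ccccc1COc1cc2c(c(OCc3ccccc3)c1)C[C@@H](O)[C@H](c1ccc(OCc3ccccc3)c(OCc3ccccc3)c1)O2 | intermediate
3 | (2S)-5,7-bis(benzyloxy)-2-[3,4-bis(benzyloxy)phenyl]chroman-3-one | c1ccccc1COc1cc2c(c(OCc3ccccc3)c1)CC(=O)[C@H](c1ccc(OCc3ccccc3)c(OCc3ccccc3)c1)O2 | intermediate
4 | (2S,3S)-5,7-bis(benzyloxy)-2-[3,4-bis(benzyloxy)phenyl]chroman-3-ol | c1ccccc1COc1cc2c(c(OCc3ccccc3)c1)C[C@H](O)[C@H](c1ccc(OCc3ccccc3)c(OCc3ccccc3)c1)O2 | intermediate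
5 | (2S,3S)-5,7-bis(benzyloxy)-2-[3,4-bis(benzyloxy)phenyl]-8-bromochroman-3-ol | c1ccccc1COc1c(Br)c2c(c(OCc3ccccc3)c1)C[C@H](O)[C@H](c1ccc(OCc3ccccc3)c(OCc3ccccc3)c1)O2 | intermediate
6 | (2S,3R)-5,7-bis(benzyloxy)-2-[3,4-bis(benzyloxy)phenyl]-6,8-dibromochroman-3-ol | c1ccccc1COc1c(Br)c2c(c(OCc3ccccc3)c1Br)C[C@@H](O)[C@H](c1ccc(OCc3ccccc3)c(OCc3ccccc3)c1)O2 | intermediate
7 | (2S,3R)-5,7-bis(benzyloxy)-2-[3,4-bis(benzyloxy)phenyl]-6,8-dibromochroman-3-yl methanesulfonate | c1ccccc1COc1c(Br)c2c(c(OCc3ccccc3)c1Br)C[C@@H](OS(C)(=O)=O)[C@H](c1ccc(OCc3ccccc3)c(OCc3ccccc3)c1)O2 | intermediate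
8 | [3,4-bis(benzyloxy)phenyl][4,6-bis(benzyloxy)-5,7-dibromo-2,3-dihydro-1-benzofuran-2-yl]methylium, C2′ configured as in 9 | c1ccccc1COc1c(Br)c(OCc3ccccc3)c2c(c1Br)O[C@H]([CH+]c1ccc(OCc3ccccc3)c(OCc3ccccc3)c1)C2 | intermediate
9 | (2S,3S)-5,7-bis(benzyloxy)-2-[3,4-bis(benzyloxy)phenyl]-6-{(R)-[3,4-bis(benzyloxy)phenyl][(2S)-4,6-bis(benzyloxy)-5,7-dibromo-2,3-dihydro-1-benzofuran-2-yl]methyl}-8-bromochroman-3-ol | c1ccccc1COc1c(Br)c(OCc3ccccc3)c2c(c1Br)O[C@H]([C@H](c1ccc(OCc3ccccc3)c(OCc3ccccc3)c1)c1c(OCc3ccccc3)c(Br)c3c(c1OCc1ccccc1)C[C@H](O)[C@H](c1ccc(OCc4ccccc4)c(OCc4ccccc4)c1)O3)C2 | intermediate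
10 | (2S,3S)-2-(3,4-dihydroxyphenyl)-6-{(R)-(3,4-dihydroxyphenyl)[(2S)-4,6-dihydroxy-2,3-dihydro-1-benzofuran-2-yl]methyl}chromane-3,5,7-triol | Oc1cc(O)c2c(c1)O[C@H]([C@H](c1ccc(O)c(O)c1)c1c(O)cc3c(c1O)C[C@H](O)[C@H](c1ccc(O)c(O)c1)O3)C2 | target

## Step count and least certain steps

Total: 8 steps. Longest linear sequence: 6 steps (1, 2, 3, 4, 7, 8).

**Step 7 (key step, proposed new method).**
- Most likely failure: poor or reversed facial selectivity in the capture of cation 8. The two faces differ only as O1′ against C3′H2; if partial bridging by O1′ or a preference for attack anti to the C–O bond dominates, the C-α epimer of 9 would form. Loss of H2′ to the aromatic 2-benzylbenzofuran is the second hazard, since the arene is hindered.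

**Step 6.**
- Most likely failure: premature ionisation of the mesylate during work-up or chromatography, with ring contraction and capture by adventitious nucleophiles, since the oxygen shift that the key step relies on is already available.
- Fallback: from 6, sulfonylate as before and, without isolation, let the mesylate solvolyse in methanol to the stable ring-contracted methyl ether (2S)-4,6-bis(benzyloxy)-2-{[3,4-bis(benzyloxy)phenyl](methoxy)methyl}-5,7-dibromo-2,3-dihydro-1-benzofuran F1 (both C-α epimers, which converge on the same cation).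
- Ionising F1 with Me3SiOTf at −78 °C in CH2Cl2 in the presence of 5 then returns to 9. The cation is here drawn from an isolable benzylic ether by a Lewis acid rather than from a sulfonate by solvolysis.

**Step 5.**
- Most likely failure: bromination of ring B (para to a benzyloxy group) competing with the second, hindered substitution at C6 of ring A.
- Fallback: from 1, brominate before protection, where the free phloroglucinol ring is far more reactive than the catechol, to give (2S,3R)-6,8-dibromo-2-(3,4-dihydroxyphenyl)chromane-3,5,7-triol F3. Benzylation (BnBr, K2CO3, DMF) then returns to 6.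

**Step 8.**
- Most likely failure: incomplete hydrodebromination of the two bromides flanked by oxygen substituents, or cleavage of the C-α–C6 bond by HBr if the buffer is outrun while eleven groups are being removed.
- Fallback: from 9, remove the bromines first by bromine–lithium exchange (n-BuLi in excess, THF, −78 °C, methanol quench) to the bromine-free octabenzyl ether (2S,3S)-5,7-bis(benzyloxy)-2-[3,4-bis(benzyloxy)phenyl]-6-{(R)-[3,4-bis(benzyloxy)phenyl][(2S)-4,6-bis(benzyloxy)-2,3-dihydro-1-benzofuran-2-yl]methyl}chroman-3-ol F2.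
- Hydrogenolysis of F2 over Pd(OH)2/C without any halide present then gives 10.

## Further compounds

F1 | step 6 | (2S)-4,6-bis(benzyloxy)-2-{[3,4-bis(benzyloxy)phenyl](methoxy)methyl}-5,7-dibromo-2,3-dihydro-1-benzofuran, both C-α epimers | c1ccccc1COc1c(Br)c(OCc3ccccc3)c2c(c1Br)O[C@H](C(OC)c1ccc(OCc3ccccc3)c(OCc3ccccc3)c1)C2
F3 | step 5 | (2S,3R)-6,8-dibromo-2-(3,4-dihydroxyphenyl)chromane-3,5,7-triol | Oc1c(Br)c2c(c(O)c1Br)C[C@@H](O)[C@H](c1ccc(O)c(O)c1)O2
F2 | step 8 | (2S,3S)-5,7-bis(benzyloxy)-2-[3,4-bis(benzyloxy)phenyl]-6-{(R)-[3,4-bis(benzyloxy)phenyl][(2S)-4,6-bis(benzyloxy)-2,3-dihydro-1-benzofuran-2-yl]methyl}chroman-3-ol | c1ccccc1COc1cc(OCc3ccccc3)c2c(c1)O[C@H]([C@H](c1ccc(OCc3ccccc3)c(OCc3ccccc3)c1)c1c(OCc3ccccc3)cc3c(c1OCc1ccccc1)C[C@H](O)[C@H](c1ccc(OCc4ccccc4)c(OCc4ccccc4)c1)O3)C2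
A1 | alternative 1 | [(2S)-4,6-bis(benzyloxy)-2,3-dihydro-1-benzofuran-2-yl][3,4-bis(benzyloxy)phenyl]methanol, either carbinol epimer | c1ccccc1COc1cc(OCc3ccccc3)c2c(c1)O[C@H](C(O)c1ccc(OCc3ccccc3)c(OCc3ccccc3)c1)C2
A2 | alternative 2 | (2R,3S)-5,7-bis(benzyloxy)-2-[3,4-bis(benzyloxy)phenyl]-6,8-dibromochroman-3-ol | c1ccccc1COc1c(Br)c2c(c(OCc3ccccc3)c1Br)C[C@H](O)[C@@H](c1ccc(OCc3ccccc3)c(OCc3ccccc3)c1)O2
A3 | alternative 2 | (2S,3S)-5,7-bis(benzyloxy)-2-[3,4-bis(benzyloxy)phenyl]-6-{(1R,2S)-1-[3,4-bis(benzyloxy)phenyl]-3-[2,4-bis(benzyloxy)-3,5-dibromo-6-hydroxyphenyl]-2-hydroxypropyl}-8-bromochroman-3-ol | Oc1c(Br)c(OCc2ccccc2)c(Br)c(OCc2ccccc2)c1C[C@H](O)[C@H](c1ccc(OCc2ccccc2)c(OCc2ccccc2)c1)c1c(OCc2ccccc2)c(Br)c3c(c1OCc1ccccc1)C[C@H](O)[C@H](c1ccc(OCc4ccccc4)c(OCc4ccccc4)c1)O3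
A4 | alternative 3 | 3,5-bis(benzyloxy)-4-{(R)-[3,4-bis(benzyloxy)phenyl][(2S)-4,6-bis(benzyloxy)-2,3-dihydro-1-benzofuran-2-yl]methyl}phenol | c1ccccc1COc1cc(OCc3ccccc3)c2c(c1)O[C@H]([C@H](c1ccc(OCc3ccccc3)c(OCc3ccccc3)c1)c1c(OCc3ccccc3)cc(O)cc1OCc1ccccc1)C2
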